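**Plan**

- Retrosynthesis: C2 is taken out of ring C (O1–C2 and C2–C3), leaving a 2-hydroxydeoxybenzoin. This is cut at O1–C8a and C4–C4a in one operation into an A-ring aryne and a B-ring arylacetic acid.
- Enabling feature: ring A carries O1 (on C8a) and the C4 carbonyl (on C4a) on neighbouring carbons, with the C5 oxygen beside C4a and the prenylated C6 para to C8a. A 3-alkoxyaryne gives this pattern when an oxygen nucleophile adds remote from the alkoxy group and the aryl anion then takes the acyl group.
- Forward, fragments: the A-ring o-silylaryl triflate comes from phloroglucinol (steps 1–7). For the B fragment the dimethylpyran ring is made first (step 8), its carbocycle is aromatised (step 9) and the acetic acid arm is added by ortho-lithiation (steps 10–15).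
- Forward, union: step 16 joins the halves without closing a ring, step 17 closes ring C with a one-carbon unit, and step 18 removes the four MOM groups.
- Stereochemistry: the only stereocentre (C3 of the chroman, R) is set by Jacobsen–Katsuki epoxidation of the 2,2-dimethylchromene and kept through benzylic hydride opening; no later step touches it.

Key step: step 16

Remark (notation): prenyl = 3-methylbut-2-en-1-yl, MOM = methoxymethyl; ring A/C atoms carry isoflavone numbers, the B-ring fragment chroman numbers.
Remark (assumption): the (R,R)-salen–Mn catalyst is taken to give the (3R,4R)-oxirane of a 2,2-dimethylchromene, as is usual for this substrate class; if the opposite sense were found, the (S,S)-catalyst would be used.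

**Route**

Step 1
Reactants: 1 phloroglucinol
Product: 2 3,5-bis(methoxymethoxy)phenol
Conditions: MOMCl (2 equiv), i-Pr2NEt, DMF–CH2Cl2, 0 °C → rt
Reagents that add atoms: chloromethyl methyl ether, COCCl
Why: Base-mediated O-alkylation with two equivalents of MOMCl gives a statistical mixture from which the bis-ether (a single compound because 1 is threefold symmetric) is separated and the mono-ether recycled.

Step 2
Reactants: 2 3,5-bis(methoxymethoxy)phenol
Product: 3 [3,5-bis(methoxymethoxy)phenoxy]triisopropylsilane
Conditions: TIPSCl, imidazole, DMF, rt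
Reagents that add atoms: chlorotriisopropylsilane, CC(C)[Si](Cl)(C(C)C)C(C)C
Why: Imidazole-promoted silylation of the remaining phenol installs a bulky, non-coordinating ether that shields its two ortho positions in the next step.

Step 3
Reactants: 3 [3,5-bis(methoxymethoxy)phenoxy]triisopropylsilane; 4 prenyl bromide (1-bromo-3-methylbut-2-ene)
Product: 6 [3,5-bis(methoxymethoxy)-4-prenylphenoxy]triisopropylsilane, via aryllithium 5 (not isolated)
Conditions: n-BuLi, THF, 0 °C → rt; CuI (10 mol %), then 4, −78 °C → rt
Reagents that add atoms: none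
Why: Directed ortho-metalation puts lithium on the one carbon flanked by two MOM ethers, and copper-catalysed SN2 allylation of the aryllithium with 4 gives the linear prenyl arene.

Step 4
Reactants: 6 [3,5-bis(methoxymethoxy)-4-prenylphenoxy]triisopropylsilane
Product: 7 3,5-bis(methoxymethoxy)-4-prenylphenol
Conditions: TBAF, THF, 0 °C; aq NH4Cl
Reagents that add atoms: none
Why: Fluoride-induced desilylation cleaves the aryl silyl ether under conditions that leave the MOM acetals and the alkene untouched.

Step 5
Reactants: 7 3,5-bis(methoxymethoxy)-4-prenylphenol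
Product: 8 3,5-bis(methoxymethoxy)-4-prenylphenyl N-isopropylcarbamate
Conditions: i-PrNCO, Et3N (cat.), CH2Cl2, rt
Reagents that add atoms: isopropyl isocyanate, CC(C)N=C=O
Why: Base-catalysed addition of the phenol to the isocyanate gives the N-monoalkyl carbamate, a strong ortho-director that can later be removed under mild amine conditions.

Step 6
Reactants: 8 3,5-bis(methoxymethoxy)-4-prenylphenyl N-isopropylcarbamate
Product: 12 3,5-bis(methoxymethoxy)-4-prenyl-2-(trimethylsilyl)phenyl N-isopropylcarbamate, via N-silyl carbamate 9 (not isolated), via ortho-lithiated N-silyl carbamate 10 (not isolated), via C-silylated N-silyl carbamate 11 (not isolated)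
Conditions: TBSOTf (1.05 equiv), TMEDA, Et2O, 0 °C → rt; n-BuLi, TMEDA, −78 °C; TMSCl, −78 °C → rt; aq NaHSO4
Reagents that add atoms: chlorotrimethylsilane, C[Si](C)(C)Cl
Why: The silyl triflate, used in only slight excess, caps the N–H in situ, after which the carbamate and the adjacent MOM ether together direct lithiation (directed ortho-metalation) to the carbon between them, equivalent on either side by symmetry, and TMSCl traps the aryllithium before work-up frees the N–H again.

Step 7
Reactants: 12 3,5-bis(methoxymethoxy)-4-prenyl-2-(trimethylsilyl)phenyl N-isopropylcarbamate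
Product: 14 3,5-bis(methoxymethoxy)-4-prenyl-2-(trimethylsilyl)phenyl trifluoromethanesulfonate, via 2-silylphenol 13 (not isolated)
Conditions: DBU, Et2NH, MeCN, 40 °C; then PhNTf2, rt
Reagents that add atoms: N-phenylbis(trifluoromethanesulfonimide), O=S(=O)(N(c1ccccc1)S(=O)(=O)C(F)(F)F)C(F)(F)F
Why: Amine-induced E1cB fragmentation of the N–H carbamate (the isocyanate is captured by Et2NH as a urea) frees the phenoxide, which is sulfonylated in the same flask to give the o-silylaryl triflate.

Step 8
Reactants: 15 cyclohexane-1,3-dione; 16 3-methylbut-2-enal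
Product: 18 2,2-dimethyl-2,6,7,8-tetrahydro-5H-chromen-5-one, via Knoevenagel oxatriene 17 (not isolated)
Conditions: ethylenediammonium diacetate (10 mol %), MeOH, rt
Reagents that add atoms: none
Why: Knoevenagel condensation gives a 1-oxatriene that closes by 6π-oxa-electrocyclisation (formal [3+3] annulation) to the 2H-pyran, so the ring oxygen and the future C5 oxygen are placed without any regiochemical choice.

Step 9
Reactants: 18 2,2-dimethyl-2,6,7,8-tetrahydro-5H-chromen-5-one
Product: 20 2,2-dimethyl-2H-chromen-5-ol, via α-phenylselanyl ketone 19 (not isolated)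
Conditions: LDA, THF, −78 °C; PhSeCl; then NaIO4, NaHCO3, THF–MeOH–H2O, rt
Reagents that add atoms: none
Why: Kinetic α′-deprotonation of the vinylogous ester and selenenylation, then selenoxide syn-elimination, give a cyclohexadienone that tautomerises to the phenol, periodate being chosen so that no peracid meets the chromene double bond.

Step 10
Reactants: 20 2,2-dimethyl-2H-chromen-5-ol
Product: 21 5-(methoxymethoxy)-2,2-dimethyl-2H-chromene
Conditions: MOMCl, i-Pr2NEt, CH2Cl2, 0 °C → rt
Reagents that add atoms: chloromethyl methyl ether, COCCl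
Why: Base-mediated O-alkylation of the phenol gives the acetal that protects it during oxidation and later serves as the ortho-directing group.

Step 11
Reactants: 21 5-(methoxymethoxy)-2,2-dimethyl-2H-chromene
Product: 22 (3R,4R)-3,4-epoxy-5-(methoxymethoxy)-2,2-dimethylchroman
Conditions: (R,R)-Jacobsen Mn(salen)Cl (4 mol %), 4-phenylpyridine N-oxide, aq NaOCl (pH 11.3), CH2Cl2, 0 °C; crude epoxide used directly
Reagents that add atoms: sodium hypochlorite, [Na+].[O-]Cl
Why: Jacobsen–Katsuki epoxidation of the cis-disubstituted styrenyl double bond of a 2,2-dimethylchromene, a privileged substrate class, sets C3 (and C4) by catalyst control, the (R,R)-complex being expected to give the (3R,4R)-oxirane.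

Step 12
Reactants: 22 (3R,4R)-3,4-epoxy-5-(methoxymethoxy)-2,2-dimethylchroman
Product: 23 (3R)-5-(methoxymethoxy)-2,2-dimethylchroman-3-ol
Conditions: LiAlH4, THF, 0 °C; aq NaOH work-up
Reagents that add atoms: none
Why: Hydride opens the oxirane by SN2 attack at the activated benzylic C4, C3 being shielded by the neighbouring quaternary carbon, so the C3–O bond and its R configuration are untouched.

Step 13
Reactants: 23 (3R)-5-(methoxymethoxy)-2,2-dimethylchroman-3-ol
Product: 24 (3R)-3,5-bis(methoxymethoxy)-2,2-dimethylchroman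
Conditions: MOMCl, i-Pr2NEt, Bu4NI (cat.), CH2Cl2, 40 °C
Reagents that add atoms: chloromethyl methyl ether, COCCl
Why: Iodide-catalysed O-alkylation of the hindered secondary alcohol gives an acetal that, unlike a silyl ether, is inert to fluoride in the aryne step and leaves with the aryl acetals at the end.

Step 14
Reactants: 24 (3R)-3,5-bis(methoxymethoxy)-2,2-dimethylchroman; 25 ethylene oxide
Product: 27 2-[(3R)-3,5-bis(methoxymethoxy)-2,2-dimethylchroman-6-yl]ethanol, via 6-lithiochroman 26 (not isolated)
Conditions: n-BuLi, TMEDA, THF, 0 °C; then 25 (THF solution), −78 °C → rt; H2O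
Reagents that add atoms: none
Why: Directed ortho-metalation by the aryl MOM ether, a stronger director than the ring ether oxygen, lithiates C6, and the aryllithium opens the epoxide to add the two-carbon arm.

Step 15
Reactants: 27 2-[(3R)-3,5-bis(methoxymethoxy)-2,2-dimethylchroman-6-yl]ethanol
Product: 29 2-[(3R)-3,5-bis(methoxymethoxy)-2,2-dimethylchroman-6-yl]acetic acid, via arylacetaldehyde 28 (not isolated)
Conditions: TEMPO (cat.), NaClO2, NaOCl (cat.), MeCN–phosphate buffer (pH 6.7), 35 °C; citric acid work-up
Reagents that add atoms: sodium chlorite, [Na+].[O-]Cl=O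
Why: TEMPO-catalysed oxidation to the aldehyde with a Pinnick-type chlorite oxidation in the same flask gives the acid at near-neutral pH, with hypochlorite only catalytic so that the electron-rich ring is not chlorinated and the acetals survive.

Step 16
Reactants: 14 3,5-bis(methoxymethoxy)-4-prenyl-2-(trimethylsilyl)phenyl trifluoromethanesulfonate; 29 2-[(3R)-3,5-bis(methoxymethoxy)-2,2-dimethylchroman-6-yl]acetic acid
Product: 32 1-[6-hydroxy-2,4-bis(methoxymethoxy)-3-prenylphenyl]-2-[(3R)-3,5-bis(methoxymethoxy)-2,2-dimethylchroman-6-yl]ethan-1-one, via aryne 30 (not isolated), via aryl anion ester 31 (not isolated)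
Conditions: CsF (4 equiv), THF, 125 °C, sealed tube (14 in slight excess)
Reagents that add atoms: none
Why: Fluoride removes the silyl group of 14 and triflate leaves, giving aryne 30 (C4a≡C8a); the cesium carboxylate of 29 adds through oxygen at C8a, the aryne carbon remote from the C5 acetal, so that the aryl anion of 31 sits at C4a, where the neighbouring oxygen stabilises it inductively. The anion then attacks the ester carbonyl through a four-membered transition state and the strained adduct opens to the ketone phenoxide, a net insertion of the aryne into the acid C–O bond with O→C acyl shift. The closest known reaction type is the fluoride-induced addition of carboxylic acids to arynes that gives o-hydroxyaryl ketones at elevated temperature. No ring is closed and no stereocentre is created; O1–C8a and C4–C4a are the two bonds formed. The step needs distal regiochemistry in the addition, secured by the C5 alkoxy group flanking the aryne, and acyl shift in preference to protonation of 31, favoured by aprotic fluoride, high temperature and the absence of any silyl ether or free hydroxyl in 29. Because addition at C8a places O1 para to the prenyl group and leaves a single free phenol, the later pyranone closure can give only the 6-prenyl isoflavone.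

Step 17
Reactants: 32 1-[6-hydroxy-2,4-bis(methoxymethoxy)-3-prenylphenyl]-2-[(3R)-3,5-bis(methoxymethoxy)-2,2-dimethylchroman-6-yl]ethan-1-one
Product: 34 5,7-bis(methoxymethoxy)-3-[(3R)-3,5-bis(methoxymethoxy)-2,2-dimethylchroman-6-yl]-6-prenyl-4H-chromen-4-one, via enaminone 33 (not isolated)
Conditions: DMF-DMA (3 equiv), toluene, 90 °C
Reagents that add atoms: N,N-dimethylformamide dimethyl acetal, COC(OC)N(C)C
Why: Condensation of the active methylene with the formamide acetal gives an enaminone, and oxa-Michael addition of the one free phenol followed by loss of dimethylamine closes the pyranone (the standard deoxybenzoin-to-isoflavone annulation).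

Step 18
Reactants: 34 5,7-bis(methoxymethoxy)-3-[(3R)-3,5-bis(methoxymethoxy)-2,2-dimethylchroman-6-yl]-6-prenyl-4H-chromen-4-one
Product: 35 5,7-dihydroxy-3-[(3R)-3,5-dihydroxy-2,2-dimethylchroman-6-yl]-6-prenyl-4H-chromen-4-one (CNP0194496.1)
Conditions: 3 M aq HCl–MeOH (1:4), 50 °C, monitored closely
Reagents that add atoms: none
Why: Acid-catalysed transacetalisation to methanol removes the three aryl and the one alkyl MOM group, a deprotection long used on prenylated flavonoids, and touches neither the stereocentre nor the pyranone.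

**Compound list**

1 | phloroglucinol (benzene-1,3,5-triol) | Oc1cc(O)cc(O)c1 | starting material
2 | 3,5-bis(methoxymethoxy)phenol | COCOc1cc(O)cc(OCOC)c1 | intermediate
3 | [3,5-bis(methoxymethoxy)phenoxy]triisopropylsilane | COCOc1cc(O[Si](C(C)C)(C(C)C)C(C)C)cc(OCOC)c1 | intermediate
4 | prenyl bromide (1-bromo-3-methylbut-2-ene) | CC(C)=CCBr | starting material
5 | 4-lithio derivative of 3 (lithium between the two MOM ethers) | [Li]c1c(OCOC)cc(O[Si](C(C)C)(C(C)C)C(C)C)cc1OCOC | intermediate (not isolated)
6 | [3,5-bis(methoxymethoxy)-4-prenylphenoxy]triisopropylsilane | COCOc1cc(O[Si](C(C)C)(C(C)C)C(C)C)cc(OCOC)c1CC=C(C)C | intermediate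
7 | 3,5-bis(methoxymethoxy)-4-prenylphenol | COCOc1cc(O)cc(OCOC)c1CC=C(C)C | intermediate
8 | 3,5-bis(methoxymethoxy)-4-prenylphenyl N-isopropylcarbamate | COCOc1cc(OC(=O)NC(C)C)cc(OCOC)c1CC=C(C)C | intermediate
9 | N-(tert-butyldimethylsilyl) derivative of carbamate 8 | COCOc1cc(OC(=O)N(C(C)C)[Si](C)(C)C(C)(C)C)cc(OCOC)c1CC=C(C)C | intermediate (not isolated)
10 | 2-lithio derivative of 9 (lithium between carbamate and MOM ether) | [Li]c1c(OC(=O)N(C(C)C)[Si](C)(C)C(C)(C)C)cc(OCOC)c(CC=C(C)C)c1OCOC | intermediate (not isolated)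
11 | 2-(trimethylsilyl) derivative of 9 | C[Si](C)(C)c1c(OC(=O)N(C(C)C)[Si](C)(C)C(C)(C)C)cc(OCOC)c(CC=C(C)C)c1OCOC | intermediate (not isolated)
12 | 3,5-bis(methoxymethoxy)-4-prenyl-2-(trimethylsilyl)phenyl N-isopropylcarbamate | C[Si](C)(C)c1c(OC(=O)NC(C)C)cc(OCOC)c(CC=C(C)C)c1OCOC | intermediate
13 | 3,5-bis(methoxymethoxy)-4-prenyl-2-(trimethylsilyl)phenol | C[Si](C)(C)c1c(O)cc(OCOC)c(CC=C(C)C)c1OCOC | intermediate (not isolated)
14 | 3,5-bis(methoxymethoxy)-4-prenyl-2-(trimethylsilyl)phenyl trifluoromethanesulfonate | C[Si](C)(C)c1c(OS(=O)(=O)C(F)(F)F)cc(OCOC)c(CC=C(C)C)c1OCOC | intermediate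
15 | cyclohexane-1,3-dione | O=C1CCCC(=O)C1 | starting material
16 | 3-methylbut-2-enal | CC(C)=CC=O | starting material
17 | 2-(3-methylbut-2-en-1-ylidene)cyclohexane-1,3-dione | CC(C)=CC=C1C(=O)CCCC1=O | intermediate (not isolated)
18 | 2,2-dimethyl-2,6,7,8-tetrahydro-5H-chromen-5-one | CC1(C)C=CC2=C(CCCC2=O)O1 | intermediate
19 | 2,2-dimethyl-6-(phenylselanyl)-2,6,7,8-tetrahydro-5H-chromen-5-one (racemic at C6) | CC1(C)C=CC2=C(CCC([Se]c3ccccc3)C2=O)O1 | intermediate (not isolated)
20 | 2,2-dimethyl-2H-chromen-5-ol | CC1(C)C=Cc2c(O)cccc2O1 | intermediate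
21 | 5-(methoxymethoxy)-2,2-dimethyl-2H-chromene | COCOc1cccc2OC(C)(C)C=Cc12 | intermediate
22 | (3R,4R)-3,4-epoxy-5-(methoxymethoxy)-2,2-dimethylchroman | COCOc1cccc2c1[C@H]3O[C@H]3C(C)(C)O2 | intermediate
23 | (3R)-5-(methoxymethoxy)-2,2-dimethylchroman-3-ol | COCOc1cccc2c1C[C@@H](O)C(C)(C)O2 | intermediate
24 | (3R)-3,5-bis(methoxymethoxy)-2,2-dimethylchroman | COCOc1cccc2c1C[C@@H](OCOC)C(C)(C)O2 | intermediate
25 | ethylene oxide | C1CO1 | starting material
26 | 6-lithio derivative of 24 | [Li]c1ccc2c(c1OCOC)C[C@@H](OCOC)C(C)(C)O2 | intermediate (not isolated)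
27 | 2-[(3R)-3,5-bis(methoxymethoxy)-2,2-dimethylchroman-6-yl]ethanol | OCCc1ccc2c(c1OCOC)C[C@@H](OCOC)C(C)(C)O2 | intermediate
28 | 2-[(3R)-3,5-bis(methoxymethoxy)-2,2-dimethylchroman-6-yl]acetaldehyde | O=CCc1ccc2c(c1OCOC)C[C@@H](OCOC)C(C)(C)O2 | intermediate (not isolated)
29 | 2-[(3R)-3,5-bis(methoxymethoxy)-2,2-dimethylchroman-6-yl]acetic acid | OC(=O)Cc1ccc2c(c1OCOC)C[C@@H](OCOC)C(C)(C)O2 | intermediate
30 | 3,5-bis(methoxymethoxy)-4-prenylbenzyne (triple bond between the former C–Si and C–OTf carbons) | COCOC1=CC#CC(OCOC)=C1CC=C(C)C | intermediate (not isolated)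
31 | cesium salt of the 2-metallated 3,5-bis(methoxymethoxy)-4-prenylphenyl ester of acid 29 | COCOc1cc(OC(=O)Cc2ccc3c(c2OCOC)C[C@@H](OCOC)C(C)(C)O3)[c-]c(OCOC)c1CC=C(C)C.[Cs+] | intermediate (not isolated)
32 | 1-[6-hydroxy-2,4-bis(methoxymethoxy)-3-prenylphenyl]-2-[(3R)-3,5-bis(methoxymethoxy)-2,2-dimethylchroman-6-yl]ethan-1-one | O=C(Cc1ccc2c(c1OCOC)C[C@@H](OCOC)C(C)(C)O2)c1c(O)cc(OCOC)c(CC=C(C)C)c1OCOC | intermediate
33 | 3-(dimethylamino)-1-[6-hydroxy-2,4-bis(methoxymethoxy)-3-prenylphenyl]-2-[(3R)-3,5-bis(methoxymethoxy)-2,2-dimethylchroman-6-yl]prop-2-en-1-one | CN(C)C=C(c1ccc2c(c1OCOC)C[C@@H](OCOC)C(C)(C)O2)C(=O)c1c(O)cc(OCOC)c(CC=C(C)C)c1OCOC | intermediate (not isolated)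
34 | 5,7-bis(methoxymethoxy)-3-[(3R)-3,5-bis(methoxymethoxy)-2,2-dimethylchroman-6-yl]-6-prenyl-4H-chromen-4-one | CC(C)=CCc1c(OCOC)cc2occ(-c3ccc4c(c3OCOC)C[C@@H](OCOC)C(C)(C)O4)c(=O)c2c1OCOC | intermediate
35 | 5,7-dihydroxy-3-[(3R)-3,5-dihydroxy-2,2-dimethylchroman-6-yl]-6-(3-methylbut-2-en-1-yl)-4H-chromen-4-one | CC(C)=CCc1c(O)cc2occ(-c3ccc4c(c3O)C[C@@H](O)C(C)(C)O4)c(=O)c2c1O | target

**Step count**

Total: 18 steps. Longest linear sequence: 11 steps (steps 8–18, from cyclohexane-1,3-dione); the aryne arm is 7 steps (steps 1–7) before the union.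

**Steps most likely to fail**

Step 16. The aryl anion may be protonated before the acyl shift, the α-methylene of the freshly formed ester being an internal proton source, or the aryne may be consumed by a second nucleophile or by ene reaction with a prenyl group; either path ends in O-arylation without the C4–C4a bond. The fallback sets out from carbamate 8 and acid 29 and returns at 32. Acid 29 is converted into its Weinreb amide F1 (MeNHOMe·HCl, EDCI, HOBt, i-Pr2NEt). Carbamate 8 is N-silylated and ortho-lithiated exactly as in step 6 to give 10, which is acylated by F1 at −78 °C to the N-silyl keto carbamate F2; aqueous work-up gives keto carbamate F3. Et2NH/DBU in MeCN then removes the carbamate and delivers 32. The C4–C4a bond is thus made by directed ortho-metalation and acylation, with the phenol oxygen in place from the start.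

Step 11. Enantioselection may be insufficient with this electron-rich chromene, or the doubly oxygen-activated benzylic epoxide may open or rearrange before it can be reduced. The fallback sets out from chromene 21 and returns at 23. Hydroboration–oxidation (BH3·THF; NaOH, H2O2) should give the racemic chromanol F4, and Dess–Martin oxidation the chromanone F5. CBS reduction with (S)-Me-CBS and BH3·SMe2, in which the quaternary C2 is the large and the benzylic CH2 the small substituent, is expected by the usual model to give (R)-23, so the stereocentre comes from ketone reduction and no epoxide is handled.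

Step 18. During the longer acid exposure that the alkyl acetal requires, the prenyl double bond may be protonated and cyclise onto a neighbouring freed phenol, or add methanol or HCl. The fallback sets out from 34 and returns at 35. Silyl-transfer deacetalisation with TESOTf and 2,2′-bipyridyl in CH2Cl2 at 0 °C turns the three aryl acetals into triethylsilyl ethers and the alkyl acetal into the bipyridinium salt F6. Water added to the same flask hydrolyses the salt to the tris-silyl ether F7. Buffered fluoride (TBAF/AcOH, THF, 0 °C) then frees the phenols and gives 35 without protic acid.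

**Further compounds**

F1 | step 16 | 2-[(3R)-3,5-bis(methoxymethoxy)-2,2-dimethylchroman-6-yl]-N-methoxy-N-methylacetamide | CON(C)C(=O)Cc1ccc2c(c1OCOC)C[C@@H](OCOC)C(C)(C)O2
F2 | step 16 | 2-{2-[(3R)-3,5-bis(methoxymethoxy)-2,2-dimethylchroman-6-yl]acetyl}-3,5-bis(methoxymethoxy)-4-prenylphenyl N-(tert-butyldimethylsilyl)-N-isopropylcarbamate | O=C(Cc1ccc2c(c1OCOC)C[C@@H](OCOC)C(C)(C)O2)c1c(OC(=O)N(C(C)C)[Si](C)(C)C(C)(C)C)cc(OCOC)c(CC=C(C)C)c1OCOC
F3 | step 16 | 2-{2-[(3R)-3,5-bis(methoxymethoxy)-2,2-dimethylchroman-6-yl]acetyl}-3,5-bis(methoxymethoxy)-4-prenylphenyl N-isopropylcarbamate | O=C(Cc1ccc2c(c1OCOC)C[C@@H](OCOC)C(C)(C)O2)c1c(OC(=O)NC(C)C)cc(OCOC)c(CC=C(C)C)c1OCOC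
F4 | step 11 | racemic 5-(methoxymethoxy)-2,2-dimethylchroman-3-ol | COCOc1cccc2c1CC(O)C(C)(C)O2
F5 | step 11 | 5-(methoxymethoxy)-2,2-dimethylchroman-3-one | COCOc1cccc2c1CC(=O)C(C)(C)O2
F6 | step 18 | 1-({[(3R)-6-[6-prenyl-5,7-bis(triethylsilyloxy)-4-oxo-4H-chromen-3-yl]-5-(triethylsilyloxy)-2,2-dimethylchroman-3-yl]oxy}methyl)-2-(pyridin-2-yl)pyridinium triflate | CC(C)=CCc1c(O[Si](CC)(CC)CC)cc2occ(-c3ccc4c(c3O[Si](CC)(CC)CC)C[C@@H](OC[n+]5ccccc5-c5ccccn5)C(C)(C)O4)c(=O)c2c1O[Si](CC)(CC)CC.[O-]S(=O)(=O)C(F)(F)F
F7 | step 18 | 3-[(3R)-3-hydroxy-2,2-dimethyl-5-(triethylsilyloxy)chroman-6-yl]-6-prenyl-5,7-bis(triethylsilyloxy)-4H-chromen-4-one | CC(C)=CCc1c(O[Si](CC)(CC)CC)cc2occ(-c3ccc4c(c3O[Si](CC)(CC)CC)C[C@@H](O)C(C)(C)O4)c(=O)c2c1O[Si](CC)(CC)CC
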